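**Retrosynthetic overview**
1. Target ⇐ global O-dealkylation (BBr3) of a per-O-alkylated bromotriphlorethol; both diaryl ether bonds are already in place.
2. Ring A–O–ring B ether ⇐ Ullmann coupling of a 2,6-dialkoxyphenol (ring A, hindered OH as nucleophile) with the unhindered bromide of a ring B–ring C dibromide.
3. Ring B–O–ring C ether ⇐ iodide-selective Ullmann coupling of 4-bromo-2,6-dimethoxyphenol with 2-bromo-5-iodo-1,3-dimethoxybenzene (from C–H borylation/iodination).
4. Ring A is the only ring built (rings B and C are bought as arenes). Its key C–C bond joins 1-ethoxyvinyllithium, a masked acetyl anion, to a carbonyl of 3-isopropoxycyclobutenedione; Moore ring expansion then gives the arene, with the enol-ether oxygen kept as a ring oxygen.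
5. The semisquarate ⇐ diisopropyl squarate by mono-reduction and acid hydrolysis.

Assumption: the target has no stereocentre and is achiral, so no stereocontrol is needed.

**Step 1**
Reactants: 1 diisopropyl squarate (3,4-diisopropoxycyclobut-3-ene-1,2-dione)
Product: 3 3-isopropoxycyclobut-3-ene-1,2-dione, via hydroxycyclobutenone 2 (not isolated)
Conditions: LiAlH(OtBu)3, THF, −78 °C; then conc. aq HCl, CH2Cl2, rt
Reagents that add atoms: water, O
Why: 1,2-hydride addition to one squarate carbonyl gives racemic carbinol 2, and acid-mediated allylic ionisation with hydrolysis of the vinylogous ester (loss of isopropanol, 1,3-oxygen transposition) gives the semisquarate, a known type of squarate-to-cyclobutenedione conversion; no stereocentre remains.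

**Step 2**
Reactants: 3 3-isopropoxycyclobut-3-ene-1,2-dione; 4 ethyl vinyl ether
Product: 9 2-ethoxy-6-isopropoxybenzene-1,4-diol, via 1-ethoxyvinyllithium 5 (not isolated), via cyclobutenone adduct 6 (not isolated), via dienylketene 7 (not isolated), via cyclohexadienone 8 (not isolated)
Conditions: 4, t-BuLi, THF, −78 to 0 °C; then 3, THF, −78 °C; aq NH4Cl; crude 6, degassed PhMe, 110 °C, Ar
Reagents that add atoms: none
Why: The masked acetyl anion 5 adds 1,2 to the more electrophilic carbonyl (the one not in vinylogous-ester conjugation), joining two carbonyl-level carbons, and the adduct undergoes Moore rearrangement (conrotatory 4π ring opening with OH outward, 6π electrocyclisation of the Z-dienylketene, tautomerisation), so the enol-ether oxygen ends as the aryl ethyl ether flanking the new central OH; no stereocentre remains.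

**Step 3**
Reactants: 9 2-ethoxy-6-isopropoxybenzene-1,4-diol
Product: 10 2-ethoxy-4,6-diisopropoxyphenol
Conditions: 2-bromopropane (1.1 equiv), K2CO3 (1.1 equiv), degassed DMF, 50 °C, Ar
Reagents that add atoms: 2-bromopropane, CC(C)Br
Why: Williamson etherification is selective for the 4-OH, which is the more acidic (meta to two alkoxy groups) and unhindered, while the secondary halide discriminates against the OH flanked by two alkoxy groups.

**Step 4**
Reactants: 11 2-bromo-1,3-dimethoxybenzene
Product: 13 2-bromo-5-iodo-1,3-dimethoxybenzene, via arylboronate 12 (not isolated)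
Conditions: B2pin2, [Ir(OMe)(cod)]2 (1 mol%), 4,4'-di-tert-butyl-2,2'-bipyridine (2 mol%), THF, 80 °C; evaporate; CuI (10 mol%), 1,10-phenanthroline (20 mol%), KI, MeOH/H2O, air, 80 °C
Reagents that add atoms: potassium iodide, [K+].[I-]; bis(pinacolato)diboron, CC1(C)OB(OC1(C)C)B1OC(C)(C)C(C)(C)O1 (its boron stays only in intermediate 12)
Why: Sterically controlled iridium-catalysed C–H borylation takes the only C–H with no ortho substituent (C5), and copper-mediated iododeboronation replaces boron ipso while leaving the aryl bromide untouched.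

**Step 5**
Reactants: 13 2-bromo-5-iodo-1,3-dimethoxybenzene; 14 4-bromo-2,6-dimethoxyphenol
Product: 15 5-bromo-2-(4-bromo-3,5-dimethoxyphenoxy)-1,3-dimethoxybenzene
Conditions: CuI (10 mol%), picolinic acid (20 mol%), K3PO4, DMSO, 80 °C, Ar
Reagents that add atoms: none
Why: Ullmann-type diaryl ether synthesis proceeds at the C–I bond, which reacts far faster than either C–Br bond (one is para to the phenoxide oxygen and deactivated, the other is flanked by two methoxy groups).

**Step 6**
Reactants: 10 2-ethoxy-4,6-diisopropoxyphenol; 15 5-bromo-2-(4-bromo-3,5-dimethoxyphenoxy)-1,3-dimethoxybenzene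
Product: 16 2-[4-(4-bromo-3,5-dimethoxyphenoxy)-3,5-dimethoxyphenoxy]-1-ethoxy-3,5-diisopropoxybenzene
Conditions: CuI (20 mol%), picolinic acid (40 mol%), K3PO4, DMSO, 110 °C, Ar
Reagents that add atoms: none
Why: Ullmann coupling of the hindered phenol occurs only at the unhindered ring B bromide, because reaction at the ring C bromide would require a diaryl ether with four ortho substituents.

**Step 7**
Reactants: 16 2-[4-(4-bromo-3,5-dimethoxyphenoxy)-3,5-dimethoxyphenoxy]-1-ethoxy-3,5-diisopropoxybenzene
Product: 17 2-[4-(4-bromo-3,5-dihydroxyphenoxy)-3,5-dihydroxyphenoxy]benzene-1,3,5-triol (target)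
Conditions: BBr3 (14 equiv), CH2Cl2, −78 °C to rt, Ar; ice-water quench; degassed work-up
Reagents that add atoms: none
Why: Lewis-acid ether cleavage by BBr3 removes all seven alkyl groups (four methyl, one ethyl, two isopropyl) as alkyl bromides, while diaryl ether C–O bonds and the aryl bromide are inert to it.

**Compound list**
1 | diisopropyl squarate (3,4-diisopropoxycyclobut-3-ene-1,2-dione) | CC(C)OC1=C(OC(C)C)C(=O)C1=O | starting material
2 | 4-hydroxy-2,3-diisopropoxycyclobut-2-en-1-one (racemic) | CC(C)OC1=C(OC(C)C)C(O)C1=O | intermediate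
3 | 3-isopropoxycyclobut-3-ene-1,2-dione | CC(C)OC1=CC(=O)C1=O | intermediate
4 | ethyl vinyl ether | C=COCC | starting material
5 | 1-ethoxyvinyllithium | [Li]C(=C)OCC | intermediate
6 | 4-(1-ethoxyvinyl)-4-hydroxy-3-isopropoxycyclobut-2-en-1-one (racemic) | O=C1C=C(OC(C)C)C1(O)C(=C)OCC | intermediate
7 | (3Z)-5-ethoxy-4-hydroxy-3-isopropoxyhexa-1,3,5-trien-1-one (dienylketene) | O=C=C/C(OC(C)C)=C(O)\C(OCC)=C | intermediate
8 | 5-ethoxy-4-hydroxy-3-isopropoxycyclohexa-2,4-dien-1-one | O=C1C=C(OC(C)C)C(O)=C(OCC)C1 | intermediate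
9 | 2-ethoxy-6-isopropoxybenzene-1,4-diol | CCOc1cc(O)cc(OC(C)C)c1O | intermediate
10 | 2-ethoxy-4,6-diisopropoxyphenol | CCOc1cc(OC(C)C)cc(OC(C)C)c1O | intermediate
11 | 2-bromo-1,3-dimethoxybenzene | COc1cccc(OC)c1Br | starting material
12 | 2-(4-bromo-3,5-dimethoxyphenyl)-4,4,5,5-tetramethyl-1,3,2-dioxaborolane | COc1cc(B2OC(C)(C)C(C)(C)O2)cc(OC)c1Br | intermediate
13 | 2-bromo-5-iodo-1,3-dimethoxybenzene | COc1cc(I)cc(OC)c1Br | intermediate
14 | 4-bromo-2,6-dimethoxyphenol | COc1cc(Br)cc(OC)c1O | starting material
15 | 5-bromo-2-(4-bromo-3,5-dimethoxyphenoxy)-1,3-dimethoxybenzene | COc1cc(Br)cc(OC)c1Oc1cc(OC)c(Br)c(OC)c1 | intermediate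
16 | 2-[4-(4-bromo-3,5-dimethoxyphenoxy)-3,5-dimethoxyphenoxy]-1-ethoxy-3,5-diisopropoxybenzene | CCOc1cc(OC(C)C)cc(OC(C)C)c1Oc1cc(OC)c(Oc2cc(OC)c(Br)c(OC)c2)c(OC)c1 | intermediate
17 | 2-[4-(4-bromo-3,5-dihydroxyphenoxy)-3,5-dihydroxyphenoxy]benzene-1,3,5-triol | Oc1cc(O)c(Oc2cc(O)c(Oc3cc(O)c(Br)c(O)c3)c(O)c2)c(O)c1 | target

**Step count**
Total steps: 7. Longest linear sequence: 5 (steps 1, 2, 3, 6, 7 from diisopropyl squarate); steps 4 and 5 form the convergent branch.

**Three steps most likely to fail**

Step 2. The risks are addition at the wrong carbonyl or in conjugate fashion, acid lability of the α-ethoxyvinyl carbinol 6, and air oxidation of hydroquinone 9. The fallback sets out from 3 (with 5 made from 4) and returns at 10. The lithium alkoxide is trapped in the flask with Me3SiCl to give 4-(1-ethoxyvinyl)-3-isopropoxy-4-(trimethylsilyloxy)cyclobut-2-en-1-one F1, which is neutral and can be purified. Thermolysis in toluene then gives 3-ethoxy-5-isopropoxy-4-(trimethylsilyloxy)phenol F2, in which the flanked oxygen is still masked. The single free OH is isopropylated under Mitsunobu conditions (i-PrOH, PPh3, DIAD) to (2-ethoxy-4,6-diisopropoxyphenoxy)trimethylsilane F3. K2CO3/MeOH desilylation gives 10, bypassing 9 and the selectivity question of step 3.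

Step 6. The risk is a sluggish Ullmann coupling of the bulky, electron-rich phenol with an aryl bromide. The fallback sets out from 15 and returns at 16. Miyaura borylation at the unhindered bromide (B2pin2, Pd(dppf)Cl2, KOAc, dioxane, 80 °C) gives 2-[4-(4-bromo-3,5-dimethoxyphenoxy)-3,5-dimethoxyphenyl]-4,4,5,5-tetramethyl-1,3,2-dioxaborolane F4. This is joined to 10 by oxidative copper coupling of the Chan–Lam type (Cu(OAc)2, pyridine, 4 Å sieves, air, CH2Cl2, rt) to give 16.

Step 5. The risk is incomplete iodide-over-bromide selectivity, leading to oligomers through the bromide of 14 or 15. The fallback sets out from 12 (isolated after the borylation stage of step 4, iodination omitted) and returns at 15. Cleavage of the pinacol ester with NaIO4 and aqueous NH4OAc gives (4-bromo-3,5-dimethoxyphenyl)boronic acid F5. Chan–Lam coupling with 14 (Cu(OAc)2, pyridine, 4 Å sieves, air, CH2Cl2, rt), to which aryl bromides are inert, gives 15.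

**Further compounds**
F1 | step 2 | 4-(1-ethoxyvinyl)-3-isopropoxy-4-(trimethylsilyloxy)cyclobut-2-en-1-one (racemic) | O=C1C=C(OC(C)C)C1(O[Si](C)(C)C)C(=C)OCC
F2 | step 2 | 3-ethoxy-5-isopropoxy-4-(trimethylsilyloxy)phenol | CCOc1cc(O)cc(OC(C)C)c1O[Si](C)(C)C
F3 | step 2 | (2-ethoxy-4,6-diisopropoxyphenoxy)trimethylsilane | CCOc1cc(OC(C)C)cc(OC(C)C)c1O[Si](C)(C)C
F4 | step 6 | 2-[4-(4-bromo-3,5-dimethoxyphenoxy)-3,5-dimethoxyphenyl]-4,4,5,5-tetramethyl-1,3,2-dioxaborolane | COc1cc(B2OC(C)(C)C(C)(C)O2)cc(OC)c1Oc1cc(OC)c(Br)c(OC)c1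
F5 | step 5 | (4-bromo-3,5-dimethoxyphenyl)boronic acid | COc1cc(B(O)O)cc(OC)c1Br
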